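**Plan**
- Retrosynthetic cuts, in order: the C12 oxygen is put back, then C13–C16 (ring D), C3–C4 (ring A), C4–C5 with C19–O (lactone), C1–C10, C9–C10 (ring B), C5–C6, and finally C8–C6 and C8–C15.
- Enabling feature: on ring C the quaternary C8 and the bridgehead C13 are 1,3-related. C8 carries C15, and C16 bears the exocyclic methylene next to C13. A C8 propargyl arm (C15–C16≡C17) and a C12 enol ether that is nucleophilic at C13 can therefore close ring D of the bicyclo[3.2.1]octane.
- Forward ring order: C (3-ethoxycyclohexenone taken to an achiral 4,4-disubstituted dienone), B (Michael closure C10→C9), δ-lactone (tethered Michael C4→C5), A (reductive Heck C3–C4), D (gold).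
- Stereochemistry: C8/C9 absolute from a catalytic desymmetrisation of the dienone; C10 from convex-face alkylation; C5 from the C20 tether; C4 from the bridge geometry of the Heck closure; C2/C3 from exo osmylation; C6 from equilibration; C13 follows from C8.

Key step: step 18

Convention: gibberellane numbering is used throughout; β is the face of H-5, H-9, C7 and C15 in the target, α the face of the C19–O–C20 bridge.
Assumption: one of the two pseudo-enantiomeric ureas of step 6 is taken to direct C10 to the dienone alkene that gives the 8,9-configuration drawn; a calibration run settles the choice.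

**Step 1**
Reactants: 1 3-ethoxycyclohex-2-en-1-one; 2 3-bromo-1-(trimethylsilyl)prop-1-yne
Product: 3 3-ethoxy-6-[3-(trimethylsilyl)prop-2-yn-1-yl]cyclohex-2-en-1-one (racemic)
Conditions: LiN(i-Pr)2, THF, −78 °C; then 2, −78 °C → rt
Reagents that add atoms: none
Why: Kinetic deprotonation of the vinylogous ester occurs at the α′ carbon (future C8) and the enolate is alkylated by the propargylic bromide (Stork–Danheiser alkylation), while the silyl cap masks the acidic alkyne C–H for the later base and palladium steps.

**Step 2**
Reactants: 3 3-ethoxy-6-[3-(trimethylsilyl)prop-2-yn-1-yl]cyclohex-2-en-1-one; 4 methyl bromoacetate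
Product: 5 methyl 2-{4-ethoxy-2-oxo-1-[3-(trimethylsilyl)prop-2-yn-1-yl]cyclohex-3-en-1-yl}acetate (racemic)
Conditions: LiN(i-Pr)2, THF, −78 °C; then 4, DMPU, −78 °C → rt
Reagents that add atoms: none
Why: A second α′-deprotonation, done while no ester is yet present, and SN2 alkylation with the α-bromo ester build quaternary C8 carrying C15 and C6–C7; the centre is racemic and loses its chirality in step 4.

**Step 3**
Reactants: 5 methyl 2-{4-ethoxy-2-oxo-1-[3-(trimethylsilyl)prop-2-yn-1-yl]cyclohex-3-en-1-yl}acetate
Product: 7 methyl 2-{4-oxo-1-[3-(trimethylsilyl)prop-2-yn-1-yl]cyclohex-2-en-1-yl}acetate (racemic), via allylic alcohol 6 (not isolated)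
Conditions: NaBH4, CeCl3·7H2O, MeOH, 0 °C; then 1 M aq HCl, THF, rt
Reagents that add atoms: water, SMILES O
Why: Luche 1,2-reduction attacks the vinylogous ester carbonyl but not the methyl ester, and acid then ionises the allylic alcohol and hydrolyses the enol ether with transposition to the 4,4-disubstituted enone (Stork–Danheiser transposition).

**Step 4**
Reactants: 7 methyl 2-{4-oxo-1-[3-(trimethylsilyl)prop-2-yn-1-yl]cyclohex-2-en-1-yl}acetate
Product: 8 methyl 2-{4-oxo-1-[3-(trimethylsilyl)prop-2-yn-1-yl]cyclohexa-2,5-dien-1-yl}acetate (achiral)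
Conditions: DDQ, 1,4-dioxane, reflux
Reagents that add atoms: none
Why: Quinone dehydrogenation of a 4,4-disubstituted cyclohexenone cannot aromatise and stops at the cross-conjugated dienone, in which C8 is prochiral and no enolisable ring hydrogen remains.

**Step 5**
Reactants: 8 methyl 2-{4-oxo-1-[3-(trimethylsilyl)prop-2-yn-1-yl]cyclohexa-2,5-dien-1-yl}acetate; 9 (E)-3-(dimethylamino)acrolein
Product: 11 methyl (E)-5-oxo-2-{4-oxo-1-[3-(trimethylsilyl)prop-2-yn-1-yl]cyclohexa-2,5-dien-1-yl}pent-3-enoate (C6 labile; racemic), via aldol adduct 10 (not isolated)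
Conditions: LiN(i-Pr)2, THF, −78 °C (slow addition of 8); then 9, −78 → 0 °C; then 1 M aq HCl, rt
Reagents that add atoms: water, SMILES O
Why: Only the ester α-hydrogens of 8 are acidic, so the C6 enolate adds to the formyl group of the vinylogous formamide and acid expels hydroxide and dimethylamine to leave the E-enal (vinylogous formylation), which installs C5, C10 and C20 in one operation.

**Step 6**
Reactants: 11 methyl (E)-5-oxo-2-{4-oxo-1-[3-(trimethylsilyl)prop-2-yn-1-yl]cyclohexa-2,5-dien-1-yl}pent-3-enoate
Product: 12 methyl 3-formyl-5-oxo-7a-[3-(trimethylsilyl)prop-2-yn-1-yl]-3a,4,5,7a-tetrahydro-3H-indene-1-carboxylate (cis-fused rings B and C; C15 β; H-9 β; formyl β and labile; C5=C6)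
Conditions: N-[3,5-bis(trifluoromethyl)phenyl]-N′-(9-deoxy-epi-cinchonin-9-yl or 9-deoxy-epi-cinchonidin-9-yl)urea (10 mol%, whichever leads to the 8,9-configuration drawn), toluene, −20 °C
Reagents that add atoms: none
Why: The C6–H of 11 is α to the ester and γ to the enal, so the quinuclidine nitrogen of the bifunctional urea deprotonates it and C10 of the delocalised anion attacks the hydrogen-bonded dienone 5-exo-trig (organocatalytic desymmetrisation of a 4,4-disubstituted cyclohexadienone by a tethered stabilised carbanion); the short tether allows only a cis fusion (C15 and H-9 both β) and the catalyst chooses between the two enantiotopic alkenes, which sets C8 and C9 in the absolute sense.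

**Step 7**
Reactants: 13 ethyl (Z)-3-iodoacrylate
Product: 14 (Z)-3-iodoprop-2-en-1-ol
Conditions: i-Bu2AlH (2.2 equiv), CH2Cl2, −78 °C; aq potassium sodium tartrate
Reagents that add atoms: none
Why: The aluminium hydride reduces the ester to the allylic alcohol at low temperature without touching the vinyl iodide or its Z geometry.

**Step 8**
Reactants: 14 (Z)-3-iodoprop-2-en-1-ol
Product: 15 (Z)-3-bromo-1-iodoprop-1-ene
Conditions: CBr4, PPh3, CH2Cl2, 0 °C
Reagents that add atoms: tetrabromomethane, SMILES BrC(Br)(Br)Br
Why: The Appel reaction converts the primary allylic alcohol into the bromide by SN2 displacement of the oxyphosphonium ion under neutral conditions that keep the Z-iodoalkene.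

**Step 9**
Reactants: 12 methyl 3-formyl-5-oxo-7a-[3-(trimethylsilyl)prop-2-yn-1-yl]-3a,4,5,7a-tetrahydro-3H-indene-1-carboxylate; 15 (Z)-3-bromo-1-iodoprop-1-ene
Product: 16 methyl 3-formyl-3-[(Z)-3-iodoprop-2-en-1-yl]-5-oxo-7a-[3-(trimethylsilyl)prop-2-yn-1-yl]-3a,4,5,7a-tetrahydro-3H-indene-1-carboxylate (quaternary C10; C1 chain β; formyl C20 α)
Conditions: Cs2CO3, MeCN, 0 °C
Reagents that add atoms: none
Why: The aldehyde is still a vinylogous 1,3-dicarbonyl acid, so carbonate forms the delocalised anion, which is alkylated (deconjugative alkylation) at C10 rather than at C6, the neighbour of quaternary C8, and from the convex β face where only H-9 adjoins, so that C1 becomes β, C20 α and the double bond settles at C5=C6 next to the ester.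

**Step 10**
Reactants: 16 the C10-quaternary aldehyde
Product: 17 methyl 3-(hydroxymethyl)-3-[(Z)-3-iodoprop-2-en-1-yl]-5-oxo-7a-[3-(trimethylsilyl)prop-2-yn-1-yl]-3a,4,5,7a-tetrahydro-3H-indene-1-carboxylate (C20 alcohol α)
Conditions: NaBH4, CH2Cl2/MeOH 1:1, −78 °C
Reagents that add atoms: none
Why: At −78 °C borohydride reduces an aldehyde much faster than a conjugated ketone or ester, and the new C20 hydroxyl cannot lactonise onto C7 because C7 and C10 are trans across C5=C6.

**Step 11**
Reactants: 17 the C20 alcohol; 18 diethylphosphonoacetic acid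
Product: 19 the C20 diethylphosphonoacetate of 17
Conditions: EDC·HCl, DMAP (cat.), CH2Cl2, 0 °C → rt
Reagents that add atoms: none
Why: Carbodiimide/DMAP esterification (Steglich type) acylates the neopentyl primary alcohol under neutral conditions and brings in C19 and C4 as a soft carbon acid tethered to the α face.

**Step 12**
Reactants: 19 the C20 diethylphosphonoacetate; 20 formaldehyde (as paraformaldehyde)
Product: 22 tricyclic α-methylene δ-lactone (rings C and B plus 19,20-lactone; C4=C18 exocyclic; H-5 β; C7 α; C1–C3 iodoallyl chain β on C10), via phosphono lactone 21 (not isolated)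
Conditions: Cs2CO3, MeCN, rt → 40 °C; then (CH2O)n, rt
Reagents that add atoms: none
Why: The phosphonate carbanion held on C20 can reach only the α face of C5 (6-exo-trig intramolecular Michael addition, cis-fused lactone), the resulting ester enolate is protonated from the open β face (C7 left α, corrected in step 16), and the Horner–Wadsworth–Emmons reaction with formaldehyde turns the α-phosphono lactone irreversibly into the α-methylene lactone.

**Step 13**
Reactants: 22 the α-methylene δ-lactone
Product: 23 methyl 12-oxo-17-(trimethylsilyl)-13,16-secogibberella-2,13-dien-16-yn-7-oate 19,20-lactone (6-epimer; C7 α; C18 methyl β; H-5 β)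
Conditions: Pd(OAc)2 (10 mol%), PPh3, HCO2Na, Et4NCl, DMF, 80 °C
Reagents that add atoms: none
Why: Zerovalent palladium inserts into the C3–I bond with retention of the Z geometry, the vinylpalladium adds 6-exo-trig across C4=C18 and formate reduces the neopentyl C18–Pd bond, which has no β-hydrogen, to the methyl group (intramolecular reductive Heck reaction); because C3 hangs from the β substituent of C10 it reaches C4 only on the face cis to C1, so quaternary C4 is fixed by the bicyclo[3.3.1] bridge and the 2-ene is left in ring A.

**Step 14**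
Reactants: 23 the tetracyclic 2-ene
Product: 24 methyl 2β,3β-dihydroxy-12-oxo-17-(trimethylsilyl)-13,16-secogibberell-13-en-16-yn-7-oate 19,20-lactone (C7 α)
Conditions: OsO4 (cat.), NMO, acetone/H2O, 0 °C → rt
Reagents that add atoms: N-methylmorpholine N-oxide, SMILES C[N+]1([O-])CCOCC1; water, SMILES O
Why: Catalytic osmylation picks the only electron-rich alkene (enone and silylalkyne react far more slowly) and comes from the exo β face because the lactone bridge covers the α face of ring A, which gives the 2β,3β-cis-diol.

**Step 15**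
Reactants: 24 the 2β,3β-diol
Product: 25 the 2β,3β-O-isopropylidene derivative of 24 (C7 α)
Conditions: 2,2-dimethoxypropane, PPTS (cat.), CH2Cl2, rt
Reagents that add atoms: 2,2-dimethoxypropane, SMILES COC(C)(C)OC
Why: Acid-catalysed transketalisation closes a five-membered acetonide on the cis-diol and protects it from the hydride, silylating and xanthate reagents that follow.

**Step 16**
Reactants: 25 the acetonide
Product: 26 methyl 2β,3β-(isopropylidenedioxy)-12-oxo-13,16-secogibberell-13-en-16-yn-7-oate 19,20-lactone (terminal alkyne; C7 β; H-6 α)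
Conditions: NaOMe (cat.), MeOH, 40 °C; AcOH quench
Reagents that add atoms: none
Why: Methoxide cleaves the alkynyl C–Si bond and equilibrates C6 through the ester enolate, moving C7 from the crowded concave α face to the β face, trans to C4, while any opened lactone recloses on neutralisation because C19 and C20 are held 1,3-diaxial.

**Step 17**
Reactants: 26 the terminal alkyne enone
Product: 28 methyl 12-(tert-butyldimethylsilyloxy)-2β,3β-(isopropylidenedioxy)-13,16-secogibberell-12-en-16-yn-7-oate 19,20-lactone, via lithium enolate 27 (not isolated)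
Conditions: LiBH(s-Bu)3, THF, −78 °C; then TBSOTf, Et3N, −78 → 0 °C
Reagents that add atoms: tert-butyldimethylsilyl triflate, SMILES CC(C)(C)[Si](C)(C)OS(=O)(=O)C(F)(F)F
Why: The bulky borohydride adds 1,4 to a cyclohexenone whose β carbon (C14) carries hydrogen, and O-silylation of the regiodefined enolate locks the double bond at C12=C13, while ester, lactone and alkyne are inert at −78 °C.

**Step 18**
Reactants: 28 the C12 silyl enol ether with the C8 propargyl arm
Product: 29 methyl 2β,3β-(isopropylidenedioxy)-12-oxogibberell-16-en-7-oate 19,20-lactone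
Conditions: Ph3PAuCl (10 mol%), AgBF4 (10 mol%), CH2Cl2/MeOH 10:1, rt → 40 °C
Reagents that add atoms: none
Why: Chloride abstraction by silver gives Ph3PAu+ (cationic monovalent gold), which binds the terminal C16≡C17 alkyne; C13 of the enol ether adds anti to gold, methanol takes the silyl group and protonates the vinyl–gold bond, leaving the C12 ketone and the C16 methylene. The closest known reaction type is the gold-catalysed carbocyclisation of silyl enol ethers onto alkynes, the silyl variant of the Conia-ene reaction. Ring D (C8, C14, C13, C16, C15) closes 5-exo-dig, whereas 6-endo attack at C17 would give a bicyclo[2.2.2]octene and is disfavoured for a terminal alkyne on this short tether. The only new stereocentre, C13, is dictated by C8, since a two-carbon bridge can span C8 and C13 only on the β face where C15 stands axial on ring C. The step needs the C12–C13 and not the C11–C12 enol ether, which step 17 secures by delivering hydride to C14 of the C13–C14 enone. Lactone, acetonide and ester are hard donors that do not compete for the soft catalyst.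

**Step 19**
Reactants: 29 the 12-ketone
Product: 30 methyl 12α-hydroxy-2β,3β-(isopropylidenedioxy)gibberell-16-en-7-oate 19,20-lactone
Conditions: NaBH4, MeOH, 0 °C
Reagents that add atoms: none
Why: Borohydride reduces only the ketone, and hydride is expected to come from the side away from the axial C9–C10 bond to give the axial 12α-alcohol, a centre that is removed in step 21.

**Step 20**
Reactants: 30 the 12α-alcohol
Product: 31 the O-(12α-yl) S-methyl dithiocarbonate (xanthate) of 30
Conditions: NaH, imidazole (cat.), THF, 0 °C; CS2; then MeI, rt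
Reagents that add atoms: carbon disulfide, SMILES S=C=S; iodomethane, SMILES CI
Why: The alkoxide route to the xanthate uses small electrophiles and so acylates even a hindered axial secondary alcohol, and the only other acidic site, C6, is already in its stable configuration.

**Step 21**
Reactants: 31 the xanthate
Product: 32 methyl 2β,3β-(isopropylidenedioxy)gibberell-16-en-7-oate 19,20-lactone
Conditions: Bu3SnH (0.5 M), AIBN (cat.), toluene, 90 °C
Reagents that add atoms: none
Why: Barton–McCombie deoxygenation replaces C12–O by C12–H, and a high stannane concentration traps the secondary C12 radical before it can add to the homoallylic C16=C17 bond and rearrange towards a bicyclo[2.2.2]octane.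

**Step 22**
Reactants: 32 the deoxygenated methyl ester
Product: 33 2β,3β-(isopropylidenedioxy)gibberell-16-en-7-oic acid 19,20-lactone
Conditions: n-PrSLi, HMPA, rt; then 1 M HCl work-up
Reagents that add atoms: none
Why: The thiolate demethylates the hindered C7 ester by SN2 attack at the methyl carbon, whereas the lactone alkyl carbon C20 is neopentyl and is not displaced.

**Step 23**
Reactants: 33 the acetonide acid
Product: 34 2β,3β-dihydroxygibberell-16-en-7-oic acid 19,20-lactone (CNP0332607.1)
Conditions: AcOH/H2O 4:1, 45 °C
Reagents that add atoms: none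
Why: Dilute acetic acid hydrolyses the acetonide but is too weak to isomerise or hydrate the C16 exocyclic methylene or to open the lactone.

**Compound list**
1 | 3-ethoxycyclohex-2-en-1-one | CCOC1=CC(=O)CCC1 | starting material
2 | 3-bromo-1-(trimethylsilyl)prop-1-yne | C[Si](C)(C)C#CCBr | starting material
3 | 3-ethoxy-6-[3-(trimethylsilyl)prop-2-yn-1-yl]cyclohex-2-en-1-one (racemic) | CCOC1=CC(=O)C(CC#C[Si](C)(C)C)CC1 | intermediate
4 | methyl bromoacetate | COC(=O)CBr | starting material
5 | methyl 2-{4-ethoxy-2-oxo-1-[3-(trimethylsilyl)prop-2-yn-1-yl]cyclohex-3-en-1-yl}acetate (racemic) | CCOC1=CC(=O)C(CC#C[Si](C)(C)C)(CC(=O)OC)CC1 | intermediate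
6 | allylic alcohol from 5 (not isolated; racemic) | CCOC1=CC(O)C(CC#C[Si](C)(C)C)(CC(=O)OC)CC1 | intermediate
7 | methyl 2-{4-oxo-1-[3-(trimethylsilyl)prop-2-yn-1-yl]cyclohex-2-en-1-yl}acetate (racemic) | COC(=O)CC1(CC#C[Si](C)(C)C)C=CC(=O)CC1 | intermediate
8 | methyl 2-{4-oxo-1-[3-(trimethylsilyl)prop-2-yn-1-yl]cyclohexa-2,5-dien-1-yl}acetate (achiral) | COC(=O)CC1(CC#C[Si](C)(C)C)C=CC(=O)C=C1 | intermediate
9 | (E)-3-(dimethylamino)acrolein | CN(C)/C=C/C=O | starting material
10 | aldol adduct of the C6 enolate with 9 (not isolated) | COC(=O)C(C(O)/C=C/N(C)C)C1(CC#C[Si](C)(C)C)C=CC(=O)C=C1 | intermediate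
11 | methyl (E)-5-oxo-2-{4-oxo-1-[3-(trimethylsilyl)prop-2-yn-1-yl]cyclohexa-2,5-dien-1-yl}pent-3-enoate (C6 labile) | COC(=O)C(/C=C/C=O)C1(CC#C[Si](C)(C)C)C=CC(=O)C=C1 | intermediate
12 | bicyclic B/C aldehyde (C15 β, H-9 β, formyl β) | C[Si](C)(C)C#CC[C@]23C=CC(=O)C[C@H]2[C@H](C=O)C=C3C(=O)OC | intermediate
13 | ethyl (Z)-3-iodoacrylate | CCOC(=O)/C=C\I | starting material
14 | (Z)-3-iodoprop-2-en-1-ol | OC/C=C\I | intermediate
15 | (Z)-3-bromo-1-iodoprop-1-ene | BrC/C=C\I | intermediate
16 | C10-quaternary aldehyde (C1 chain β, C20 formyl α) | C[Si](C)(C)C#CC[C@]23C=CC(=O)C[C@H]2[C@](C=O)(C/C=C\I)C=C3C(=O)OC | intermediate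
17 | C20 primary alcohol | C[Si](C)(C)C#CC[C@]23C=CC(=O)C[C@H]2[C@](CO)(C/C=C\I)C=C3C(=O)OC | intermediate
18 | diethylphosphonoacetic acid | OC(=O)CP(=O)(OCC)OCC | starting material
19 | C20 diethylphosphonoacetate | C[Si](C)(C)C#CC[C@]23C=CC(=O)C[C@H]2[C@](COC(=O)CP(=O)(OCC)OCC)(C/C=C\I)C=C3C(=O)OC | intermediate
20 | formaldehyde (from paraformaldehyde) | C=O | starting material
21 | α-phosphono δ-lactone (not isolated; C4 undefined, present as its caesium salt) | C[Si](C)(C)C#CC[C@]23C=CC(=O)C[C@H]2[C@@]1(C/C=C\I)COC(=O)C(P(=O)(OCC)OCC)[C@H]1[C@H]3C(=O)OC | intermediate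
22 | α-methylene δ-lactone (H-5 β, C7 α) | C[Si](C)(C)C#CC[C@]23C=CC(=O)C[C@H]2[C@@]1(C/C=C\I)COC(=O)C(=C)[C@H]1[C@H]3C(=O)OC | intermediate
23 | tetracyclic 2-ene, 6-epimer | C[Si](C)(C)C#CC[C@]23C=CC(=O)C[C@H]2[C@]12COC(=O)[C@](C)(C=CC1)[C@H]2[C@H]3C(=O)OC | intermediate
24 | 2β,3β-diol, 6-epimer | C[Si](C)(C)C#CC[C@]23C=CC(=O)C[C@H]2[C@]12COC(=O)[C@](C)([C@@H](O)[C@@H](O)C1)[C@H]2[C@H]3C(=O)OC | intermediate
25 | acetonide, 6-epimer | C[Si](C)(C)C#CC[C@]23C=CC(=O)C[C@H]2[C@]12COC(=O)[C@](C)([C@@H](OC4(C)C)[C@@H](O4)C1)[C@H]2[C@H]3C(=O)OC | intermediate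
26 | terminal alkyne enone, C7 β | C#CC[C@]23C=CC(=O)C[C@H]2[C@]12COC(=O)[C@](C)([C@@H](OC4(C)C)[C@@H](O4)C1)[C@H]2[C@@H]3C(=O)OC | intermediate
27 | lithium C12 enolate (not isolated) | [Li+].C#CC[C@]23CC=C([O-])C[C@H]2[C@]12COC(=O)[C@](C)([C@@H](OC4(C)C)[C@@H](O4)C1)[C@H]2[C@@H]3C(=O)OC | intermediate
28 | C12 tert-butyldimethylsilyl enol ether (precursor of the key step) | C#CC[C@]23CC=C(O[Si](C)(C)C(C)(C)C)C[C@H]2[C@]12COC(=O)[C@](C)([C@@H](OC4(C)C)[C@@H](O4)C1)[C@H]2[C@@H]3C(=O)OC | intermediate
29 | 12-oxo 16-methylene bicyclo[3.2.1]octane (product of the key step) | C=C1C[C@]23C[C@H]1C(=O)C[C@H]2[C@]12COC(=O)[C@](C)([C@@H](OC4(C)C)[C@@H](O4)C1)[C@H]2[C@@H]3C(=O)OC | intermediate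
30 | 12α-alcohol | C=C1C[C@]23C[C@H]1[C@@H](O)C[C@H]2[C@]12COC(=O)[C@](C)([C@@H](OC4(C)C)[C@@H](O4)C1)[C@H]2[C@@H]3C(=O)OC | intermediate
31 | 12α-xanthate | C=C1C[C@]23C[C@H]1[C@@H](OC(=S)SC)C[C@H]2[C@]12COC(=O)[C@](C)([C@@H](OC4(C)C)[C@@H](O4)C1)[C@H]2[C@@H]3C(=O)OC | intermediate
32 | 12-deoxy methyl ester acetonide | C=C1C[C@]23C[C@H]1CC[C@H]2[C@]12COC(=O)[C@](C)([C@@H](OC4(C)C)[C@@H](O4)C1)[C@H]2[C@@H]3C(=O)OC | intermediate
33 | C7 acid acetonide | C=C1C[C@]23C[C@H]1CC[C@H]2[C@]12COC(=O)[C@](C)([C@@H](OC4(C)C)[C@@H](O4)C1)[C@H]2[C@@H]3C(=O)O | intermediate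
34 | 2β,3β-dihydroxygibberell-16-en-7-oic acid 19,20-lactone (CNP0332607.1) | C=C1C[C@]23C[C@H]1CC[C@H]2[C@]12COC(=O)[C@](C)([C@@H](O)[C@@H](O)C1)[C@H]2[C@@H]3C(=O)O | target

**Step count**
Total step count: 23.
Longest linear sequence: 21 (steps 1–6 and 9–23); steps 7 and 8 are a two-step side branch.

**Steps most likely to fail**

Step 6. What may go wrong: ring closure may be slow, the catalyst may discriminate poorly between the two enantiotopic dienone alkenes, and enantiomeric purity may erode through retro-Michael reaction of the stabilised anion. The fallback sets out from 11 and returns at 12. It replaces ion pairing of the carbon acid by covalent activation of the aldehyde. 2-[Diphenyl(trimethylsilyloxy)methyl]pyrrolidine of the appropriate hand with benzoic acid in toluene condenses with the enal to the dienamine F1. Its α carbon C10 closes onto C9 in a Rauhut–Currier-type cyclisation, with the silyloxydiphenylmethyl group shielding one face of C10. Hydrolysis of the iminium ion returns the amine and gives 12. With the aminovinyl unit on the convex face, the face of C10 that the amine leaves open is expected to decide which enantiomeric series forms.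

Step 13. What may go wrong: 7-endo insertion at the exocyclic CH2, which is the electronically preferred carbon of the acrylate; cyclopropane formation from the neopentylpalladium intermediate and the new 2-ene; or premature reduction of the C–I bond. The fallback sets out from 22 and returns at 23. It sets C4 by convex-face attack of an electrophile and closes ring A by metathesis.
- Pd(PPh3)4/Bu3SnH removes iodine to give the allyl lactone F2.
- [(Ph3P)CuH]6 hydrometallates the unhindered exocyclic acrylate faster than the enone, whose β carbon C14 is neopentyl. The copper enolate is trapped by acetaldehyde on the face cis to H-5 and C1 (reductive aldol reaction) to give the aldol F3.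
- The Burgess reagent dehydrates it, necessarily towards the methyl group, to the vinyl lactone F4.
- The second-generation Grubbs catalyst closes C2=C3 to 23, the silyl cap keeping the alkyne out of enyne metathesis.

Step 5. What may go wrong: the ester enolate may condense with the dienone of a second molecule, and its addition to the weakly electrophilic vinylogous formamide may be sluggish. The fallback sets out from 8 and returns at 11. It avoids a kinetic lithium enolate. A Claisen condensation with methyl formate (NaH, THF) is driven by formation of the stabilised sodium enolate and gives the α-formyl ester F5. A Wittig reaction with (triphenylphosphoranylidene)acetaldehyde then extends F5 by C10 and C20 to the E-enal 11.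

**Further compounds**
F1 | step 6 | dienamine of 11 with 2-[diphenyl(trimethylsilyloxy)methyl]pyrrolidine (one enantiomer; the SMILES omits the configuration of the amine) | COC(=O)C(=C/C=C/N1CCCC1C(c1ccccc1)(c1ccccc1)O[Si](C)(C)C)C1(CC#C[Si](C)(C)C)C=CC(=O)C=C1
F2 | step 13 | C10-allyl α-methylene δ-lactone | C[Si](C)(C)C#CC[C@]23C=CC(=O)C[C@H]2[C@@]1(CC=C)COC(=O)C(=C)[C@H]1[C@H]3C(=O)OC
F3 | step 13 | C4-methyl C4-(1-hydroxyethyl) lactone (carbinol centre undefined) | C[Si](C)(C)C#CC[C@]23C=CC(=O)C[C@H]2[C@@]1(CC=C)COC(=O)[C@](C)(C(C)O)[C@H]1[C@H]3C(=O)OC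
F4 | step 13 | C4-methyl C4-vinyl lactone | C[Si](C)(C)C#CC[C@]23C=CC(=O)C[C@H]2[C@@]1(CC=C)COC(=O)[C@](C)(C=C)[C@H]1[C@H]3C(=O)OC
F5 | step 5 | methyl 3-oxo-2-{4-oxo-1-[3-(trimethylsilyl)prop-2-yn-1-yl]cyclohexa-2,5-dien-1-yl}propanoate | COC(=O)C(C=O)C1(CC#C[Si](C)(C)C)C=CC(=O)C=C1
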